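## Retrosynthetic overview

- The target is catechin-(4α→6)-catechin-(4α→6)-epicatechin. The plan rests on ring C of the middle unit. This is the O1–C2–C3–C4 bridge on ring A (C8a, C4a), whose C4 also carries C6 of the epicatechin unit and whose C2, C3 and C4 substituents are all trans.
- The last operations are reductive removal of an acyl group from the middle C3 oxygen, then hydrogenolysis of 14 benzyl ethers and one bromine cap.
- The key disconnection cuts C8a–O1, C4a–C4, C3–C4 and O1–C2 together. This gives three pieces: a C4a≡C8a aryne of middle ring A that already bears the finished upper catechin at C6, an epicatechin-6-carbaldehyde (its C=O becomes C4 and O1), and an (E)-styryl ester (C2, C3, ring B).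
- Aryne precursor: (+)-catechin is oxidised at C4 and joined 4α to threefold-symmetric phloroglucinol. The hydroxyl para to the new bond is singled out, ortho-iodinated and converted into the o-silylaryl triflate. Aldehyde: (−)-epicatechin, bromine cap at C8, formylation at C6. Ester: boron–Wittig olefination, then copper-catalysed C–O coupling.
- Ring order: all rings of the upper and lower units come from the natural flavanols, middle ring A from phloroglucinol and ring B from the benzaldehyde. Middle ring C is the only ring built, and it is closed last.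

Key step: step 18

Assumption: rotamers about the C4–aryl bonds interconvert at room temperature and are not counted as stereoisomers. The pendant phenyl ring of 6–14 becomes ring A of the middle unit (C1' = C6, C3' = C4a, C4' = C8a).

## Route

Step 1
Reactants: 1 (+)-catechin
Product: 2 5,7,3',4'-tetra-O-benzylcatechin
Conditions: BnBr (4.4 equiv), K2CO3, DMF, 0 °C → rt
Reagents that add atoms: benzyl bromide, BrCc1ccccc1
Why: Williamson etherification in which K2CO3 deprotonates only the four phenols, so the secondary C3 alcohol stays free and C2 and C3 are untouched.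

Step 2
Reactants: 2 5,7,3',4'-tetra-O-benzylcatechin
Product: 3 3,5,7,3',4'-penta-O-benzylcatechin
Conditions: NaH, BnBr, DMF, 0 °C → rt
Reagents that add atoms: benzyl bromide, BrCc1ccccc1
Why: Williamson etherification of the remaining secondary alkoxide, which cannot epimerise C2 because all phenols are capped and ring C cannot open to a quinone methide.

Step 3
Reactants: 3 3,5,7,3',4'-penta-O-benzylcatechin
Product: 4 (2R,3S,4S)-4β-(2-ethoxyethoxy)-penta-O-benzylcatechin
Conditions: DDQ (2 equiv), 2-ethoxyethanol (5 equiv), CH2Cl2, rt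
Reagents that add atoms: 2-ethoxyethanol, CCOCCO
Why: Oxidative benzylic C–H etherification in which DDQ takes hydride from C4, the position activated by O1 and the 5- and 7-oxygens, and the alcohol adds to give the 4β ether, a centre that is erased again in step 4.

Step 4
Reactants: 4 (2R,3S,4S)-4β-(2-ethoxyethoxy)-penta-O-benzylcatechin; 5 phloroglucinol
Product: 6 4α-(2,4,6-trihydroxyphenyl)-penta-O-benzylcatechin (2,3-trans-3,4-trans)
Conditions: 5 (6 equiv), BF3·OEt2 (0.3 equiv), Et2O–CH2Cl2, −20 → 0 °C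
Reagents that add atoms: none
Why: Friedel–Crafts alkylation of the kind used for interflavan bonds, in which acid ionises the C4 ether, threefold-symmetric phloroglucinol in excess can give only one regioisomer, and attack anti to the C3 benzyloxy group sets C4 as 3,4-trans (4α).

Step 5
Reactants: 6 4α-(2,4,6-trihydroxyphenyl)-penta-O-benzylcatechin
Product: 7 4α-[2,6-dihydroxy-4-(triisopropylsilyloxy)phenyl]-penta-O-benzylcatechin
Conditions: i-Pr3SiCl (1.05 equiv), imidazole, DMF, −20 → 0 °C
Reagents that add atoms: triisopropylsilyl chloride, CC(C)[Si](Cl)(C(C)C)C(C)C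
Why: Sterically controlled O-silylation, since the bulky chlorosilane should react at the hydroxyl para to the flavanyl group (two ortho hydrogens) much faster than at the two hydroxyls that flank the secondary C4 carbon.

Step 6
Reactants: 7 4α-[2,6-dihydroxy-4-(triisopropylsilyloxy)phenyl]-penta-O-benzylcatechin
Product: 8 4α-[2,6-dibenzyloxy-4-(triisopropylsilyloxy)phenyl]-penta-O-benzylcatechin
Conditions: BnBr (3 equiv), K2CO3, n-Bu4NI (cat.), dry DMF, rt → 40 °C
Reagents that add atoms: benzyl bromide, BrCc1ccccc1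
Why: Williamson etherification of the two hindered phenols under anhydrous carbonate, conditions that an aryl triisopropylsilyl ether tolerates.

Step 7
Reactants: 8 4α-[2,6-dibenzyloxy-4-(triisopropylsilyloxy)phenyl]-penta-O-benzylcatechin
Product: 9 4α-(2,6-dibenzyloxy-4-hydroxyphenyl)-penta-O-benzylcatechin
Conditions: n-Bu4NF, AcOH (1:1), THF, 0 °C
Reagents that add atoms: none
Why: Fluoride-induced desilylation driven by Si–F bond formation, buffered with acetic acid so that the electron-rich phenoxide is protonated at once.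

Step 8
Reactants: 9 4α-(2,6-dibenzyloxy-4-hydroxyphenyl)-penta-O-benzylcatechin
Product: 10 4α-(2,6-dibenzyloxy-4-hydroxy-3-iodophenyl)-penta-O-benzylcatechin
Conditions: I2 (1.0 equiv), NaHCO3, THF–H2O, 0 °C
Reagents that add atoms: iodine, II
Why: Electrophilic iodination through the phenoxide, in which unactivated I2 attacks only the free phenol ring, the two positions ortho to its hydroxyl are equivalent, and the fully benzylated rings remain inert.

Step 9
Reactants: 10 4α-(2,6-dibenzyloxy-4-hydroxy-3-iodophenyl)-penta-O-benzylcatechin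
Product: 11 4α-[2,6-dibenzyloxy-3-iodo-4-(trimethylsilyloxy)phenyl]-penta-O-benzylcatechin
Conditions: (Me3Si)2NH, THF, 65 °C; evaporate
Reagents that add atoms: hexamethyldisilazane, C[Si](C)(C)N[Si](C)(C)C
Why: O-silylation of the phenol with hexamethyldisilazane, which gives only ammonia as by-product, so the ether can be used after evaporation.

Step 10
Reactants: 11 4α-[2,6-dibenzyloxy-3-iodo-4-(trimethylsilyloxy)phenyl]-penta-O-benzylcatechin
Product: 14 4α-(2,6-dibenzyloxy-4-triflyloxy-3-trimethylsilylphenyl)catechin pentabenzyl ether, via aryllithium 12 (not isolated), via lithium silylphenoxide 13 (not isolated)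
Conditions: n-BuLi (1.1 equiv), THF, −95 → −78 °C; then Tf2O, −95 → −78 °C
Reagents that add atoms: triflic anhydride, O=S(=O)(OS(=O)(=O)C(F)(F)F)C(F)(F)F
Why: Iodine–lithium exchange (far faster than benzylic deprotonation at this temperature), 1,3-retro-Brook O→C silyl migration and triflation of the resulting phenoxide, the standard sequence to o-silylaryl triflates.

Step 11
Reactants: 15 (−)-epicatechin
Product: 16 5,7,3',4'-tetra-O-benzylepicatechin
Conditions: BnBr (4.4 equiv), K2CO3, DMF, 0 °C → rt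
Reagents that add atoms: benzyl bromide, BrCc1ccccc1
Why: Williamson etherification selective for the four phenols, as in step 1, with the 2,3-cis centres untouched.

Step 12
Reactants: 16 5,7,3',4'-tetra-O-benzylepicatechin
Product: 17 3,5,7,3',4'-penta-O-benzylepicatechin
Conditions: NaH, BnBr, DMF, 0 °C → rt
Reagents that add atoms: benzyl bromide, BrCc1ccccc1
Why: Williamson etherification of the axial C3 alkoxide, without risk to C2 because no free phenol remains.

Step 13
Reactants: 17 3,5,7,3',4'-penta-O-benzylepicatechin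
Product: 18 8-bromo-penta-O-benzylepicatechin
Conditions: NBS (1.0 equiv), CH2Cl2, −78 °C → rt
Reagents that add atoms: N-bromosuccinimide, O=C1CCC(=O)N1Br
Why: Electrophilic aromatic bromination, for which C8 is the more reactive and less hindered ring A position of 5,7-dibenzylated flavan-3-ols, so one equivalent caps C8 and leaves C6 open.

Step 14
Reactants: 18 8-bromo-penta-O-benzylepicatechin
Product: 20 8-bromo-penta-O-benzylepicatechin-6-carbaldehyde, via C6 iminium chloride 19 (not isolated)
Conditions: POCl3 (3 equiv), DMF, 0 → 70 °C; then ice–water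
Reagents that add atoms: N,N-dimethylformamide, CN(C)C=O; water, O
Why: Vilsmeier–Haack formylation, which with C8 capped can occur only at C6, the one carbon still activated by three oxygen donors, while catechol ring B is too weak a nucleophile for the chloroiminium ion.

Step 15
Reactants: 21 3,4-dibenzyloxybenzaldehyde; 22 bis(pinacolatoboryl)methane
Product: 24 (E)-2-(3,4-dibenzyloxyphenyl)vinylboronic acid pinacol ester, via lithiated diborylmethane 23 (not isolated)
Conditions: 22, LiTMP, THF, 0 °C; then 21, −78 °C → rt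
Reagents that add atoms: none
Why: Boron–Wittig olefination, in which the α-boryl carbanion adds to the aldehyde and syn B–O elimination should give the (E)-alkenyl boronate.

Step 16
Reactants: 24 (E)-2-(3,4-dibenzyloxyphenyl)vinylboronic acid pinacol ester
Product: 25 potassium (E)-2-(3,4-dibenzyloxyphenyl)vinyltrifluoroborate
Conditions: KHF2 (aq), MeOH, rt
Reagents that add atoms: potassium hydrogen difluoride, [K+].[F-].F
Why: Boronate-to-trifluoroborate exchange, which does not touch the alkene geometry and should give a crystalline salt.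

Step 17
Reactants: 25 potassium (E)-2-(3,4-dibenzyloxyphenyl)vinyltrifluoroborate; 26 (S)-2-methoxy-2-phenylacetic acid
Product: 27 (E)-2-(3,4-dibenzyloxyphenyl)vinyl (S)-2-methoxy-2-phenylacetate
Conditions: CuBr (10 mol %), 4-(dimethylamino)pyridine (20 mol %), 4 Å MS, O2 (1 atm), MeCN, 60 °C
Reagents that add atoms: none
Why: Copper-catalysed oxidative Chan–Lam-type C–O coupling of alkenyl trifluoroborates with carboxylic acids, which is stereospecific at the alkene so that the (E)-geometry is carried over, and which leaves the α-centre of the acid unaffected.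

Step 18
Reactants: 14 4α-(2,6-dibenzyloxy-4-triflyloxy-3-trimethylsilylphenyl)catechin pentabenzyl ether; 20 8-bromo-penta-O-benzylepicatechin-6-carbaldehyde; 27 (E)-2-(3,4-dibenzyloxyphenyl)vinyl (S)-2-methoxy-2-phenylacetate
Product: 31 perbenzylated 8-bromo trimer bearing the middle C3 oxygen as its (S)-2-methoxy-2-phenylacetate, via aryne 28 (not isolated), via benzoxete 29 (not isolated), via o-quinone methide 30 (not isolated)
Conditions: CsF (4 equiv), 20 (2 equiv), 27 (4 equiv), 4 Å MS, toluene–MeCN (2:1), 50 °C, 14 added over 8 h; then 80 °C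
Reagents that add atoms: none
Why: Proposed new method: fluoride attack on the C4a silyl group of 14 expels the C8a triflate to give aryne 28, the carbonyl oxygen of 20 (made nucleophilic by three ring oxygen donors) adds to C8a, the terminus remote from the inductively withdrawing C5 benzyloxy group, the C4a aryl anion collapses onto the carbonyl carbon to close the four-membered benzoxete 29 (formal 2+2), and 29 opens by a 4π electrocyclic process with outward rotation of the aryl group to the (E)-o-quinone methide 30. Ring C is then closed intermolecularly in one concerted but asynchronous inverse-electron-demand hetero-Diels–Alder (4+2) addition of 27 across O1=C8a–C4a=C4, with C3–C4 bonding ahead of O1–C2. The closest known reaction types are the aryne–aldehyde 2+2/ring-opening cascade, in which the methide is taken up by a second aryne to give 9-arylxanthenes, and the cycloaddition of separately generated o-quinone methides with (E)-β-substituted styrenes to 2,3-trans-2,4-cis flavans, but their union with an enol ester as the 2π partner has no precedent. The required orientation (C2 to O1, C3 to C4) is not owed to the enol-ester oxygen, whose lone pair alone would polarise the alkene the other way, but to the 4-benzyloxy group of ring B, which stabilises positive charge building up at C2 far better than the acyl-damped oxygen can at C3, and this is why an ester and not an enol ether is used. C2 and C3 come out trans by suprafacial addition to the (E)-alkene, C4 comes out 2,4-cis and 3,4-trans by endo placement of ring B under the (E)-methide with the acyloxy group exo, and the absolute sense depends on the (S)-O-methylmandeloyl group, whose phenyl ring in the extended conformer (s-trans enol ester, methoxy syn-periplanar to C=O) covers the C2-Si/C3-Re face, so that bonding on the C2-Re/C3-Si face should give 2R,3S; this last control is the weakest, and the wrong-face all-trans isomer is a diastereomer that chromatography should remove. Chemoselectivity needs the aryne to meet 20 before it meets 30 or the alkene of 27, which slow addition of 14 to an excess of both partners should secure, while the C8 bromine of 20 blocks the only free nucleophilic carbon of its ring A.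

Step 19
Reactants: 31 perbenzylated 8-bromo trimer (S)-2-methoxy-2-phenylacetate
Product: 32 perbenzylated 8-bromo trimer with free middle C3 hydroxyl
Conditions: i-Bu2AlH (4 equiv), CH2Cl2, −78 → −20 °C; aq Rochelle salt
Reagents that add atoms: none
Why: Reductive ester cleavage at the acyl carbon, which frees the C3 alkoxide without breaking the C3–O bond and leaves benzyl ethers, the aryl bromide and all stereocentres untouched.

Step 20
Reactants: 32 perbenzylated 8-bromo trimer with free middle C3 hydroxyl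
Product: 33 catechin-(4α→6)-catechin-(4α→6)-epicatechin (CNP0163146.3)
Conditions: H2 (1 atm), Pd(OH)2/C, NaOAc (1.5 equiv), THF–MeOH–H2O, rt
Reagents that add atoms: none
Why: Catalytic hydrogenolysis, which should cleave the 14 benzyl ethers and the C8 aryl bromide in one operation while acetate buffers the hydrogen bromide so that the acid-labile interflavan bonds and C2 centres are preserved.

## Compound list

1 | (+)-catechin, (2R,3S) | Oc1cc(O)c2c(c1)O[C@H](c1ccc(O)c(O)c1)[C@@H](O)C2 | starting material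
2 | 5,7,3',4'-tetra-O-benzylcatechin | c9ccccc9COc1cc(OCc9ccccc9)c2c(c1)O[C@H](c7ccc(OCc9ccccc9)c(OCc9ccccc9)c7)[C@@H](O)C2 | intermediate
3 | 3,5,7,3',4'-penta-O-benzylcatechin | c9ccccc9COc1cc(OCc9ccccc9)c2c(c1)O[C@H](c7ccc(OCc9ccccc9)c(OCc9ccccc9)c7)[C@@H](OCc9ccccc9)C2 | intermediate
4 | (2R,3S,4S)-4β-(2-ethoxyethoxy)-penta-O-benzylcatechin | c9ccccc9COc1cc(OCc9ccccc9)c2c(c1)O[C@H](c7ccc(OCc9ccccc9)c(OCc9ccccc9)c7)[C@@H](OCc9ccccc9)[C@H]2OCCOCC | intermediate
5 | phloroglucinol | Oc1cc(O)cc(O)c1 | starting material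
6 | 4α-(2,4,6-trihydroxyphenyl)-penta-O-benzylcatechin | c9ccccc9COc1cc(OCc9ccccc9)c2c(c1)O[C@H](c7ccc(OCc9ccccc9)c(OCc9ccccc9)c7)[C@@H](OCc9ccccc9)[C@@H]2c1c(O)cc(O)cc1O | intermediate
7 | 4α-[2,6-dihydroxy-4-(triisopropylsilyloxy)phenyl]-penta-O-benzylcatechin | c9ccccc9COc1cc(OCc9ccccc9)c2c(c1)O[C@H](c7ccc(OCc9ccccc9)c(OCc9ccccc9)c7)[C@@H](OCc9ccccc9)[C@@H]2c1c(O)cc(O[Si](C(C)C)(C(C)C)C(C)C)cc1O | intermediate
8 | 4α-[2,6-dibenzyloxy-4-(triisopropylsilyloxy)phenyl]-penta-O-benzylcatechin | c9ccccc9COc1cc(OCc9ccccc9)c2c(c1)O[C@H](c7ccc(OCc9ccccc9)c(OCc9ccccc9)c7)[C@@H](OCc9ccccc9)[C@@H]2c1c(OCc9ccccc9)cc(O[Si](C(C)C)(C(C)C)C(C)C)cc1OCc9ccccc9 | intermediate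
9 | 4α-(2,6-dibenzyloxy-4-hydroxyphenyl)-penta-O-benzylcatechin | c9ccccc9COc1cc(OCc9ccccc9)c2c(c1)O[C@H](c7ccc(OCc9ccccc9)c(OCc9ccccc9)c7)[C@@H](OCc9ccccc9)[C@@H]2c1c(OCc9ccccc9)cc(O)cc1OCc9ccccc9 | intermediate
10 | 4α-(2,6-dibenzyloxy-4-hydroxy-3-iodophenyl)-penta-O-benzylcatechin | c9ccccc9COc1cc(OCc9ccccc9)c2c(c1)O[C@H](c7ccc(OCc9ccccc9)c(OCc9ccccc9)c7)[C@@H](OCc9ccccc9)[C@@H]2c1c(OCc9ccccc9)cc(O)c(I)c1OCc9ccccc9 | intermediate
11 | 4α-[2,6-dibenzyloxy-3-iodo-4-(trimethylsilyloxy)phenyl]-penta-O-benzylcatechin | c9ccccc9COc1cc(OCc9ccccc9)c2c(c1)O[C@H](c7ccc(OCc9ccccc9)c(OCc9ccccc9)c7)[C@@H](OCc9ccccc9)[C@@H]2c1c(OCc9ccccc9)cc(O[Si](C)(C)C)c(I)c1OCc9ccccc9 | intermediate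
12 | aryllithium from 11 (Li in place of I), not isolated | c9ccccc9COc1cc(OCc9ccccc9)c2c(c1)O[C@H](c7ccc(OCc9ccccc9)c(OCc9ccccc9)c7)[C@@H](OCc9ccccc9)[C@@H]2c1c(OCc9ccccc9)cc(O[Si](C)(C)C)c([Li])c1OCc9ccccc9 | intermediate
13 | lithium phenoxide after O→C silyl shift, not isolated | [Li+].c9ccccc9COc1cc(OCc9ccccc9)c2c(c1)O[C@H](c7ccc(OCc9ccccc9)c(OCc9ccccc9)c7)[C@@H](OCc9ccccc9)[C@@H]2c1c(OCc9ccccc9)cc([O-])c([Si](C)(C)C)c1OCc9ccccc9 | intermediate
14 | 4α-(2,6-dibenzyloxy-4-triflyloxy-3-trimethylsilylphenyl)catechin pentabenzyl ether | c9ccccc9COc1cc(OCc9ccccc9)c2c(c1)O[C@H](c7ccc(OCc9ccccc9)c(OCc9ccccc9)c7)[C@@H](OCc9ccccc9)[C@@H]2c1c(OCc9ccccc9)cc(OS(=O)(=O)C(F)(F)F)c([Si](C)(C)C)c1OCc9ccccc9 | intermediate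
15 | (−)-epicatechin, (2R,3R) | Oc1cc(O)c2c(c1)O[C@H](c1ccc(O)c(O)c1)[C@H](O)C2 | starting material
16 | 5,7,3',4'-tetra-O-benzylepicatechin | c9ccccc9COc1cc(OCc9ccccc9)c2c(c1)O[C@H](c7ccc(OCc9ccccc9)c(OCc9ccccc9)c7)[C@H](O)C2 | intermediate
17 | 3,5,7,3',4'-penta-O-benzylepicatechin | c9ccccc9COc1cc(OCc9ccccc9)c2c(c1)O[C@H](c7ccc(OCc9ccccc9)c(OCc9ccccc9)c7)[C@H](OCc9ccccc9)C2 | intermediate
18 | 8-bromo-penta-O-benzylepicatechin | c9ccccc9COc1cc(OCc9ccccc9)c2c(c1Br)O[C@H](c7ccc(OCc9ccccc9)c(OCc9ccccc9)c7)[C@H](OCc9ccccc9)C2 | intermediate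
19 | C6 dimethyliminium chloride of 18, not isolated | [Cl-].C[N+](C)=Cc4c(OCc9ccccc9)c(Br)c5c(c4OCc9ccccc9)C[C@@H](OCc9ccccc9)[C@@H](c7ccc(OCc9ccccc9)c(OCc9ccccc9)c7)O5 | intermediate
20 | 8-bromo-penta-O-benzylepicatechin-6-carbaldehyde | O=Cc4c(OCc9ccccc9)c(Br)c5c(c4OCc9ccccc9)C[C@@H](OCc9ccccc9)[C@@H](c7ccc(OCc9ccccc9)c(OCc9ccccc9)c7)O5 | intermediate
21 | 3,4-dibenzyloxybenzaldehyde | O=Cc1ccc(OCc2ccccc2)c(OCc2ccccc2)c1 | starting material
22 | bis(pinacolatoboryl)methane | CC1(C)OB(CB2OC(C)(C)C(C)(C)O2)OC1(C)C | starting material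
23 | lithiated bis(pinacolatoboryl)methane, not isolated | [Li]C(B1OC(C)(C)C(C)(C)O1)B1OC(C)(C)C(C)(C)O1 | intermediate
24 | (E)-2-(3,4-dibenzyloxyphenyl)vinylboronic acid pinacol ester | CC1(C)OB(/C=C/c2ccc(OCc3ccccc3)c(OCc3ccccc3)c2)OC1(C)C | intermediate
25 | potassium (E)-2-(3,4-dibenzyloxyphenyl)vinyltrifluoroborate | [K+].F[B-](F)(F)/C=C/c1ccc(OCc2ccccc2)c(OCc2ccccc2)c1 | intermediate
26 | (S)-2-methoxy-2-phenylacetic acid | CO[C@H](C(=O)O)c1ccccc1 | starting material
27 | (E)-2-(3,4-dibenzyloxyphenyl)vinyl (S)-2-methoxy-2-phenylacetate | CO[C@@H](c1ccccc1)C(=O)O/C=C/c1ccc(OCc2ccccc2)c(OCc2ccccc2)c1 | intermediate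
28 | C4a≡C8a aryne of middle ring A carrying the upper unit at C6, not isolated | c9ccccc9COc1cc(OCc9ccccc9)c2c(c1)O[C@H](c7ccc(OCc9ccccc9)c(OCc9ccccc9)c7)[C@@H](OCc9ccccc9)[C@@H]2C1=C(OCc9ccccc9)C#CC=C1OCc9ccccc9 | intermediate
29 | benzoxete (O1–C8a, C4a–C4 formed; C4 configuration transient), not isolated | c9ccccc9COc1cc(OCc9ccccc9)c2c(c1)O[C@H](c7ccc(OCc9ccccc9)c(OCc9ccccc9)c7)[C@@H](OCc9ccccc9)[C@@H]2c1c(OCc9ccccc9)cc3OC(c4c(OCc9ccccc9)c(Br)c5c(c4OCc9ccccc9)C[C@@H](OCc9ccccc9)[C@@H](c7ccc(OCc9ccccc9)c(OCc9ccccc9)c7)O5)c3c1OCc9ccccc9 | intermediate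
30 | (E)-o-quinone methide (C8a=O, C4a=C4), not isolated | c9ccccc9COc1cc(OCc9ccccc9)c2c(c1)O[C@H](c7ccc(OCc9ccccc9)c(OCc9ccccc9)c7)[C@@H](OCc9ccccc9)[C@@H]2C1=C(OCc9ccccc9)/C(=C\c4c(OCc9ccccc9)c(Br)c5c(c4OCc9ccccc9)C[C@@H](OCc9ccccc9)[C@@H](c7ccc(OCc9ccccc9)c(OCc9ccccc9)c7)O5)C(=O)C=C1OCc9ccccc9 | intermediate
31 | perbenzylated trimer, Br at C8 of the lower unit, middle C3 oxygen as (S)-2-methoxy-2-phenylacetate, middle ring C 2,3-trans-3,4-trans (2R,3S) | c9ccccc9COc1cc(OCc9ccccc9)c2c(c1)O[C@H](c7ccc(OCc9ccccc9)c(OCc9ccccc9)c7)[C@@H](OCc9ccccc9)[C@@H]2c1c(OCc9ccccc9)cc2c(c1OCc9ccccc9)[C@@H](c4c(OCc9ccccc9)c(Br)c5c(c4OCc9ccccc9)C[C@@H](OCc9ccccc9)[C@@H](c7ccc(OCc9ccccc9)c(OCc9ccccc9)c7)O5)[C@H](OC(=O)[C@@H](OC)c8ccccc8)[C@@H](c7ccc(OCc9ccccc9)c(OCc9ccccc9)c7)O2 | intermediate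
32 | the same trimer with free middle C3 hydroxyl | c9ccccc9COc1cc(OCc9ccccc9)c2c(c1)O[C@H](c7ccc(OCc9ccccc9)c(OCc9ccccc9)c7)[C@@H](OCc9ccccc9)[C@@H]2c1c(OCc9ccccc9)cc2c(c1OCc9ccccc9)[C@@H](c4c(OCc9ccccc9)c(Br)c5c(c4OCc9ccccc9)C[C@@H](OCc9ccccc9)[C@@H](c7ccc(OCc9ccccc9)c(OCc9ccccc9)c7)O5)[C@H](O)[C@@H](c7ccc(OCc9ccccc9)c(OCc9ccccc9)c7)O2 | intermediate
33 | catechin-(4α→6)-catechin-(4α→6)-epicatechin | Oc1cc(O)c2c(c1)O[C@H](c1ccc(O)c(O)c1)[C@@H](O)[C@@H]2c1c(O)cc2c(c1O)[C@@H](c1c(O)cc3c(c1O)C[C@@H](O)[C@@H](c1ccc(O)c(O)c1)O3)[C@H](O)[C@@H](c1ccc(O)c(O)c1)O2 | target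

## Step count and risks

Total step count: 20. Longest linear sequence: 13 steps (steps 1–10, then 18–20, from (+)-catechin).

**Step 18 (three-component ring C closure).**
- What may go wrong:
  - The cycloaddition may be sluggish, because the methide is crowded and strongly stabilised by its donor groups.
  - The aryne may be consumed by the accumulating methide or by the alkene of the ester.
  - Fluoride may induce acyl transfer from the enol ester.
  - The methide may equilibrate between E and Z against the C5 benzyloxy group, which would erode the 2,4-cis outcome.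
  - Facial selectivity may be poor.
- Fallback: Lewis-acid interflavan coupling with halogen capping, which is known chemistry. It sets out from 4 and 18 and returns at 33.
  - Compound 4 is brominated with one equivalent of NBS to 8-bromo-4β-(2-ethoxyethoxy)-penta-O-benzylcatechin F1, and with two equivalents to the 6,8-dibromo analogue F2.
  - F1 is ionised with BF3·OEt2 in CH2Cl2 at −78 °C in the presence of an excess of 18, whose only free ring A carbon is C6. This should give the 8,8-dibromo perbenzylated catechin-(4α→6)-epicatechin dimer F3.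
  - F3 again has a single free nucleophilic carbon, C6 of its upper unit. It is coupled in the same way with the doubly capped F2 to give the tetrabromo perbenzylated trimer F4.
  - Hydrogenolysis under the conditions of step 20, with more acetate, removes 15 benzyl groups and four bromines and gives 33.

**Step 5 (site-selective silylation).**
- What may go wrong: the silyl group may spread over the flanking hydroxyls, or double silylation may occur, and either blurs the differentiation of the three oxygens.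
- Fallback: the differentiation is moved from the crowded adduct to the small nucleophile. It sets out from 4 and returns at 8.
  - Commercial 3,5-dibenzyloxyphenol is silylated with i-Pr3SiCl and imidazole to 1,3-dibenzyloxy-5-(triisopropylsilyloxy)benzene F5.
  - F5 is used in excess in the Friedel–Crafts coupling with 4 (BF3·OEt2, CH2Cl2, −78 °C).
  - The bulky silyloxy group should disfavour its two ortho positions, so that attack between the two benzyloxy groups gives 8. The regioisomer is removed by chromatography.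

**Step 17 (copper-catalysed enol ester formation).**
- What may go wrong: the electron-rich styryl trifluoroborate may undergo protodeboronation or oxidative homocoupling, and the product may epimerise at the α-carbon under the amine co-catalyst.
- Fallback: it sets out from 21 and 26 and returns at 27.
  - Aldehyde 21 is homologated (Seyferth–Gilbert reaction with the Ohira–Bestmann reagent, K2CO3, MeOH) to 4-ethynyl-1,2-dibenzyloxybenzene F6.
  - Ruthenium-catalysed anti-Markovnikov addition of acid 26 (Ru(2-methylallyl)2(dppb), toluene, 60 °C) gives (Z)-2-(3,4-dibenzyloxyphenyl)vinyl (S)-2-methoxy-2-phenylacetate F7.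
  - Thiyl-radical-mediated Z→E isomerisation (PhSSPh, visible light) converts F7 into the more stable (E)-ester 27.

## Further compounds

F1 | step 18 | 8-bromo-4β-(2-ethoxyethoxy)-penta-O-benzylcatechin | c9ccccc9COc1cc(OCc9ccccc9)c2c(c1Br)O[C@H](c7ccc(OCc9ccccc9)c(OCc9ccccc9)c7)[C@@H](OCc9ccccc9)[C@H]2OCCOCC
F2 | step 18 | 6,8-dibromo-4β-(2-ethoxyethoxy)-penta-O-benzylcatechin | c9ccccc9COc1c(Br)c(OCc9ccccc9)c2c(c1Br)O[C@H](c7ccc(OCc9ccccc9)c(OCc9ccccc9)c7)[C@@H](OCc9ccccc9)[C@H]2OCCOCC
F3 | step 18 | 8-bromo-penta-O-benzylcatechin-(4α→6)-8-bromo-penta-O-benzylepicatechin | c9ccccc9COc1cc(OCc9ccccc9)c2c(c1Br)O[C@H](c7ccc(OCc9ccccc9)c(OCc9ccccc9)c7)[C@@H](OCc9ccccc9)[C@@H]2c4c(OCc9ccccc9)c(Br)c5c(c4OCc9ccccc9)C[C@@H](OCc9ccccc9)[C@@H](c7ccc(OCc9ccccc9)c(OCc9ccccc9)c7)O5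
F4 | step 18 | tetrabromo pentadeca-O-benzyl catechin-(4α→6)-catechin-(4α→6)-epicatechin | c9ccccc9COc1c(Br)c(OCc9ccccc9)c2c(c1Br)O[C@H](c7ccc(OCc9ccccc9)c(OCc9ccccc9)c7)[C@@H](OCc9ccccc9)[C@@H]2c1c(OCc9ccccc9)c(Br)c2c(c1OCc9ccccc9)[C@@H](c4c(OCc9ccccc9)c(Br)c5c(c4OCc9ccccc9)C[C@@H](OCc9ccccc9)[C@@H](c7ccc(OCc9ccccc9)c(OCc9ccccc9)c7)O5)[C@H](OCc9ccccc9)[C@@H](c7ccc(OCc9ccccc9)c(OCc9ccccc9)c7)O2
F5 | step 5 | 1,3-dibenzyloxy-5-(triisopropylsilyloxy)benzene | CC(C)[Si](Oc1cc(OCc2ccccc2)cc(OCc2ccccc2)c1)(C(C)C)C(C)C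
F6 | step 17 | 4-ethynyl-1,2-dibenzyloxybenzene | C#Cc1ccc(OCc2ccccc2)c(OCc2ccccc2)c1
F7 | step 17 | (Z)-2-(3,4-dibenzyloxyphenyl)vinyl (S)-2-methoxy-2-phenylacetate | CO[C@@H](c1ccccc1)C(=O)O/C=C\c1ccc(OCc2ccccc2)c(OCc2ccccc2)c1
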